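Guaiane numbering is used, with primes on the ether-bridged, santonin-derived half. The retrosynthesis cuts, in order: the unprimed lactone (O–C12, C7–C11); C1–C10; the cyclopropane bonds C8–C6 and C8–C7 with C9=C10; C5–C6; the oxygens on C4' and C3'; and C2–C2' with C3–C5'.
Enabling feature: the unprimed seven-membered ring C1–C5–C6–C7–C8–C9–C10 has oxygen on C6 and the methyl carbinol C10 bonded to the ring-fusion methine C1. It is therefore a masked cyclohepta-1,4-diene (C5=C6, C8=C9), the Cope product of an alkoxycyclopropane C6–C7–C8 that carries the ring A alkene C5=C1 on C6 and an alkene C9=C10 on C8.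
Forward: santonin gives the primed 5/7/lactone unit, C10' is inverted, and the derived cyclopentadiene adds cyclopent-4-ene-1,3-dione (ring A and the norbornene). Oxidative cyclisation closes the ether bridge. Stille coupling, cyclopropanation and boron–Wittig olefination build the substrate, the [3,3] shift closes the seven-membered ring, and alkylation plus reduction close the last lactone.
Stereochemistry: C1', C6', C7', C11' come from santonin and C10' from face-selective methyl addition. C2, C3, C2', C5' come from the endo, anti Diels–Alder reaction, and C3', C4' from syn delivery out of the C10' perrhenate. C1 comes from the convex face of ring A, and C10 from the alkenylboronate geometry plus retentive oxidation. C11 comes from (S)-lactate by inversion, and C7 and C6 from substrate control.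
Design points: C10 carries boron during the shift, because its geometry (boron trans to C8) is fixed by synthesis, whereas the matching enol ether is the contra-thermodynamic isomer. C4 stays trigonal (exocyclic methylene) because the endo methyl on C4' leaves no room for an α substituent. The cage is saturated first, so no retro-Diels–Alder reaction can compete.
Key step: step 20

Remark: 22, 23 and 26 are drawn as the cis cyclopropane of the sense that rearranges directly. The other isomers from step 17 are carried along, since C6 and C8 become trigonal in step 20. 11 is drawn as the diketone although it will be largely enolised.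
Remark: α is the face of ring A that carries the cage. Exo and endo refer to the norbornane C2'–C3'–C4'–C5'–C3–C2 with C1' as the one-carbon bridge.

Step 1
Reactants: 1 (−)-α-santonin
Product: 2 isophotosantonic lactone (10'α-hydroxy-3'-oxo-1'αH-guai-4'-en-12',6'α-olide)
Conditions: hν (medium-pressure Hg lamp, Pyrex), AcOH–H2O 1:1, reflux
Reagents that add atoms: water, O
Why: Photochemical rearrangement of the cross-conjugated cyclohexadienone in aqueous acid, in which water captures the rearranged cation at C10' from the α face, gives the 5/7 skeleton with H-1' α and leaves C6', C7' and C11' untouched.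

Step 2
Reactants: 2 isophotosantonic lactone
Product: 3 3'β,10'α-dihydroxyguai-4'-en-12',6'α-olide
Conditions: NaBH4, CeCl3·7H2O, MeOH, 0 °C
Reagents that add atoms: none
Why: Luche 1,2-reduction of the cyclopentenone, with hydride expected from the α face opposite the β methyl group on C10'; the configuration at C3' is lost again in step 7.

Step 3
Reactants: 3 3'β,10'α-dihydroxyguai-4'-en-12',6'α-olide
Product: 4 3'β-acetoxy-10'α-hydroxyguai-4'-en-12',6'α-olide
Conditions: Ac2O, pyridine, DMAP (cat.), CH2Cl2, 0 °C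
Reagents that add atoms: acetic anhydride, CC(=O)OC(C)=O
Why: DMAP-catalysed acylation distinguishes the secondary allylic alcohol from the hindered tertiary one and installs the leaving group used in step 7.

Step 4
Reactants: 4 3'β-acetoxy-10'α-hydroxyguai-4'-en-12',6'α-olide
Product: 5 3'β-acetoxyguaia-4',10'(14')-dien-12',6'α-olide
Conditions: SOCl2, pyridine, −20 to 0 °C
Reagents that add atoms: none
Why: Chlorosulfite formation and E2 elimination, in which H-1' is syn to the α leaving group and cannot take part, so the methyl group offers the antiperiplanar hydrogen and the exocyclic alkene should prevail.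

Step 5
Reactants: 5 3'β-acetoxyguaia-4',10'(14')-dien-12',6'α-olide
Product: 7 3'β-acetoxy-10'-oxo-14'-norguai-4'-en-12',6'α-olide, via vicinal diol 6 (not isolated)
Conditions: OsO4 (cat.), NaIO4, 2,6-lutidine, dioxane–H2O 3:1, rt
Reagents that add atoms: osmium tetroxide, O=[Os](=O)(=O)=O; sodium periodate, [Na+].[O-]I(=O)(=O)=O
Why: Lemieux–Johnson cleavage, in which OsO4 takes the unhindered 1,1-disubstituted alkene rather than the tetrasubstituted C4'=C5' bond and periodate cleaves the diol to the ketone.

Step 6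
Reactants: 7 3'β-acetoxy-10'-oxo-14'-norguai-4'-en-12',6'α-olide
Product: 8 3'β-acetoxy-10'β-hydroxyguai-4'-en-12',6'α-olide (10'-epimer of 4)
Conditions: MeMgBr, anhydrous CeCl3, THF, −78 °C
Reagents that add atoms: methylmagnesium bromide, C[Mg]Br
Why: Organocerium 1,2-addition is non-basic enough to avoid enolisation towards C1' and loss of the allylic acetate, is faster on the ketone than on acetate or lactone, and should enter from the α face next to H-1' and away from C2', which places the new hydroxyl β and inverts C10' relative to 2.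

Step 7
Reactants: 8 3'β-acetoxy-10'β-hydroxyguai-4'-en-12',6'α-olide
Product: 9 10'β-hydroxy-1'αH-guaia-2',4'-dien-12',6'α-olide (cyclopentadiene)
Conditions: Pd(PPh3)4 (cat.), Et3N, THF, 60 °C
Reagents that add atoms: none
Why: Palladium-catalysed elimination of an allylic acetate (Tsuji–Trost ionisation, then loss of a proton from the π-allyl complex) gives the cyclopentadiene under nearly neutral conditions that spare the tertiary alcohol.

Step 8
Reactants: 9 10'β-hydroxy-1'αH-guaia-2',4'-dien-12',6'α-olide; 10 cyclopent-4-ene-1,3-dione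
Product: 11 endo Diels–Alder adduct (new bonds C2–C2' and C3–C5'; ring A a cyclopentane-1,3-dione with carbonyls at C1 and C4; C3'=C4' alkene; free 10'β-hydroxyl)
Conditions: CH2Cl2, 0 °C to rt
Reagents that add atoms: none
Why: Normal-demand Diels–Alder reaction with a symmetrical and very reactive dienophile, which should outrun dimerisation of 9 and raises no regiochemical question, adding endo and to the α face of the diene anti to C10' on the sp3 carbon C1', which sets C2, C3, C2' and C5'.

Step 9
Reactants: 11 endo Diels–Alder adduct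
Product: 12 vinylogous acyl triflate (C1–OTf, C1=C5, C4=O)
Conditions: Tf2O (1 equiv), Et3N, CH2Cl2, −78 °C
Reagents that add atoms: triflic anhydride, O=S(=O)(OS(=O)(=O)C(F)(F)F)C(F)(F)F
Why: O-Sulfonylation of the enolised 1,3-dione, in which the oxygen on C1 lies beside the bridgehead CH (C2') while that on C4 is crowded by the quaternary bridgehead C5' and its C6' branch, so the bulky anhydride should take the C1 oxygen and leave the tertiary alcohol alone.

Step 10
Reactants: 12 vinylogous acyl triflate
Product: 13 ring A enone (C4=O, C5=C1, both alkene carbons CH)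
Conditions: Pd(OAc)2 (cat.), PPh3, HCO2H, Et3N (excess), DMF, 60 °C
Reagents that add atoms: none
Why: Palladium-catalysed formate reduction of an alkenyl triflate (oxidative addition, formate exchange, decarboxylation, reductive elimination) replaces the C1 oxygen by hydrogen and leaves the C4 enone.

Step 11
Reactants: 13 ring A enone
Product: 14 5-iodo enone (C4=O, C5(I)=C1H)
Conditions: I2, pyridine–CH2Cl2 1:1, rt
Reagents that add atoms: iodine, [I][I]
Why: α-Iodination of a cycloalkenone by conjugate addition of pyridine, iodination of the enolate and elimination, while C3'=C4' is shielded on both faces (C10' above, ring A below) and should stay inert.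

Step 12
Reactants: 14 5-iodo enone
Product: 15 iodo diene (C15H2=C4, C5(I)=C1H)
Conditions: Ph3PCH3Br, KOtBu, THF, 0 °C to rt
Reagents that add atoms: methyltriphenylphosphonium bromide, C[P+](c1ccccc1)(c1ccccc1)c1ccccc1.[Br-]
Why: Wittig methylenation of the still accessible C4 ketone brings in C15 while C4 stays trigonal, which is needed because after step 13 the endo methyl on C4' leaves no room for an α substituent on C4.

Step 13
Reactants: 15 iodo diene
Product: 16 cage alcohol (ether C10'–O–C4' exo, 3'-hydroxyl exo, C4' methyl endo)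
Conditions: Re2O7, 2,6-lutidine, CH2Cl2, rt; aq. NaHCO3 work-up
Reagents that add atoms: dirhenium heptoxide, O=[Re](=O)(=O)O[Re](=O)(=O)=O
Why: Hydroxyl-directed syn-oxidative cyclisation of a bishomoallylic alcohol, in which the perrhenate ester of the 10'-hydroxyl held over the exo face of C3'=C4' delivers the alkoxy oxygen to C4' and an oxo oxygen to C3' on the same face, closing the tetrahydrofuran and setting both centres exo and cis as the target requires.

Step 14
Reactants: 16 cage alcohol
Product: 17 3'-O-TBS ether of 16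
Conditions: TBSOTf, 2,6-lutidine, CH2Cl2, 0 °C
Reagents that add atoms: tert-butyldimethylsilyl triflate, CC(C)(C)[Si](C)(C)OS(=O)(=O)C(F)(F)F
Why: Silyl triflate silylation of the hindered secondary alcohol protects it against carbene O–H insertion, hydride and amide bases.

Step 15
Reactants: 17 3'-O-TBS iodo diene; 18 tributyl(1-ethoxyvinyl)stannane
Product: 19 triene enol ether (C5 bears C6(OEt)=C7H2; C4=C15H2; C5=C1H)
Conditions: Pd2(dba)3, AsPh3, CuI (cat.), NMP, 50 °C
Reagents that add atoms: none
Why: Stille coupling of the alkenyl iodide forms C5–C6 and delivers C6 as an ethyl enol ether, the donor alkene for the cyclopropanation.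

Step 16
Reactants: 20 2-bromo-N-methoxy-N-methylacetamide
Product: 21 2-diazo-N-methoxy-N-methylacetamide
Conditions: N,N'-ditosylhydrazine, DBU, THF, 0 °C
Reagents that add atoms: N,N'-ditosylhydrazine, Cc1ccc(cc1)S(=O)(=O)NNS(=O)(=O)c1ccc(C)cc1
Why: N-Alkylation of the ditosylhydrazine followed by double elimination of sulfinate is a standard conversion of a bromoacetyl compound into the acceptor-stabilised diazo compound.

Step 17
Reactants: 19 triene enol ether; 21 2-diazo-N-methoxy-N-methylacetamide
Product: 22 ethoxycyclopropane amide (C6(OEt)(ring A)–C7H2–C8H–C9(=O)N(OMe)Me; drawn with ring A and C9 cis)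
Conditions: Rh2(OAc)4 (cat.), CH2Cl2, rt, slow addition of 21
Reagents that add atoms: none
Why: Rhodium-carbenoid cyclopropanation selects the most electron-rich alkene C6=C7 (addition to C4=C15 would force C4 tetrahedral against the cage and C5=C1 is trisubstituted) and is not expected to be stereoselective, which is tolerated because C6 and C8 become trigonal in step 20.

Step 18
Reactants: 22 ethoxycyclopropane amide
Product: 23 ethoxycyclopropane carbaldehyde (C9HO on C8)
Conditions: Cp2Zr(H)Cl, THF, rt; H2O/silica work-up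
Reagents that add atoms: none
Why: Hydrozirconation of the tertiary amide gives a stable zirconated hemiaminal that releases the aldehyde on work-up, a reduction that leaves lactones and hindered alkenes alone.

Step 19
Reactants: 23 ethoxycyclopropane carbaldehyde; 24 1,1-bis(pinacolboryl)ethane
Product: 26 cage-fused cis-ethoxycyclopropane bearing ring A (C5=C1) on C6 and the (Z)-2-(pinacolboryl)prop-1-enyl group (C9=C10) on C8, via lithiated diborylethane 25 (not isolated)
Conditions: 24, LiTMP, THF, 0 °C; then 23, −78 °C to rt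
Reagents that add atoms: none
Why: Boron–Wittig olefination, in which the α-boryl carbanion adds to the aldehyde and syn B–O elimination through the less crowded rotamer should leave the remaining boryl group trans to C8 and the methyl group cis to it.

Step 20
Reactants: 26 cage-fused cis-ethoxycyclopropane with (Z)-alkenylboronate
Product: 27 hydroazulene with C5=C6 ethyl enol ether, C8=C9 alkene, C4=C15 methylene, H-1 α and C10 bearing α methyl and β pinacolboryl
Conditions: o-xylene, BHT (trace), base-washed sealed tube, 110 °C, then 165 °C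
Reagents that add atoms: none
Why: The cis isomer of 26 adopts the boat-shaped transition state in which C5=C1 and C9=C10 both lie over the three-membered ring, and in one concerted [3,3] shift C1 bonds to C10 while C6–C8 breaks, the strain of the cyclopropane paying for the tertiary–quaternary bond. The closest known reaction type is the thermal divinylcyclopropane–cycloheptadiene (Cope) rearrangement of alkoxy- and siloxy-substituted divinylcyclopropanes, here with a pinacolboryl group as a bystander on one alkene terminus. The seven-membered ring C1–C5–C6–C7–C8–C9–C10 closes by ring expansion of the cyclopropane and emerges as the cis,cis-1,4-diene C5=C6/C8=C9. C1 is set by the cage, which covers the α face of ring A so that C10 can only arrive from the convex β face (H-1 α), and C10 is set by the alkene geometry, since in the boat the substituent trans to C8 (boron) ends up cis to C2 and the methyl group trans to it. The step needs all cyclopropane diastereomers to converge, and this should be secured by the donor on C6: trans and face-mismatched isomers open reversibly at C6–C8 to an ethoxyallyl/borylallyl diradical at the higher temperature and re-close until they reach the one reactive cis form. The saturated cage rules out a retro-Diels–Alder reaction, and C4 stays trigonal throughout, so nothing is pressed against the endo methyl on C4'.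

Step 21
Reactants: 27 hydroazulene boronate
Product: 28 10β-hydroxy hydroazulene (tertiary allylic alcohol; enol ether and methylene retained)
Conditions: sodium perborate tetrahydrate, THF–H2O 1:1, rt
Reagents that add atoms: sodium perborate, [Na+].[Na+].O[B-]1(O)OO[B-](O)(O)OO1
Why: Oxidation of the tertiary allylboronate by 1,2-migration from boron to oxygen proceeds with retention, so the β hydroxyl on C10 should be obtained under conditions mild enough for enol ether and lactone.

Step 22
Reactants: 28 10β-hydroxy hydroazulene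
Product: 29 dienone alcohol (C4(CH3)=C5–C6=O, C8=C9, 10β-OH)
Conditions: PPTS (cat.), acetone–H2O 10:1, 0 °C to rt
Reagents that add atoms: water, O
Why: Hydrolysis of the dienol ether C15=C4–C5=C6–OEt, by protonation at C15 or at C5 followed by conjugation, gives the tetrasubstituted C4=C5 enone without an oxidation step and without touching H-1.

Step 23
Reactants: 29 dienone alcohol
Product: 30 enone alcohol (C8–C9 saturated)
Conditions: 2-nitrobenzenesulfonylhydrazide, Et3N, CH2Cl2, rt
Reagents that add atoms: none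
Why: Diimide reduction is a concerted syn hydrogen transfer that takes the cis-disubstituted C8=C9 alkene and ignores the tetrasubstituted enone.

Step 24
Reactants: 30 enone alcohol
Product: 31 10-O-TES ether of 30
Conditions: TESOTf, 2,6-lutidine, CH2Cl2, −20 °C
Reagents that add atoms: triethylsilyl triflate, CC[Si](CC)(CC)OS(=O)(=O)C(F)(F)F
Why: Silyl triflate protection of the tertiary alcohol removes the only acidic proton ahead of the enolate chemistry.

Step 25
Reactants: 31 10-O-TES enone; 32 ethyl (S)-2-(trifluoromethylsulfonyloxy)propanoate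
Product: 34 keto ester with the (11S)-1-ethoxycarbonylethyl group β on C7 (H-7 α), via lithium enolate 33 (not isolated)
Conditions: LDA (1 equiv), THF, −78 °C; DMPU; then 32, −78 to −40 °C
Reagents that add atoms: none
Why: Kinetic α'-deprotonation of the cross-conjugated enone at C7 (more acidic than the lactone α position) and SN2 alkylation with the lactate triflate, in which inversion gives (11S), the electrophile should approach the β face away from the cage, and C7 remains epimerisable towards the pseudo-equatorial side chain.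

Step 26
Reactants: 34 keto ester
Product: 36 bis-silylated anabsin (3'-O-TBS and 10-O-TES), via hydroxy ester 35 (not isolated)
Conditions: NaBH4, CeCl3·7H2O, MeOH, −40 °C; then PPTS, toluene, 60 °C
Reagents that add atoms: none
Why: Luche 1,2-reduction with hydride from the β face (the α face lies towards the cage) should give the pseudo-equatorial 6α alcohol trans to the C7 side chain, and acid-catalysed transesterification closes the trans-fused γ-lactone.

Step 27
Reactants: 36 bis-silylated anabsin
Product: 37 anabsin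
Conditions: HF·pyridine, pyridine, THF, 0 °C to rt
Reagents that add atoms: none
Why: Fluoride-driven cleavage of both silyl ethers under buffered conditions should leave the lactones, the ether bridge, the tetrasubstituted alkene and the tertiary alcohol intact.

Compound list
1 | (−)-α-santonin | C[C@H]1[C@@H]2CC[C@]3(C=CC(=O)C(=C3[C@H]2OC1=O)C)C | starting material
2 | isophotosantonic lactone | CC1=C2[C@H]3OC(=O)[C@@H](C)[C@@H]3CC[C@@](C)(O)[C@@H]2CC1=O | intermediate
3 | 3'β,10'α-dihydroxyguai-4'-en-12',6'α-olide | CC1=C2[C@H]3OC(=O)[C@@H](C)[C@@H]3CC[C@@](C)(O)[C@@H]2C[C@@H]1O | intermediate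
4 | 3'β-acetoxy-10'α-hydroxyguai-4'-en-12',6'α-olide | CC1=C2[C@H]3OC(=O)[C@@H](C)[C@@H]3CC[C@@](C)(O)[C@@H]2C[C@@H]1OC(C)=O | intermediate
5 | 3'β-acetoxyguaia-4',10'(14')-dien-12',6'α-olide | CC1=C2[C@H]3OC(=O)[C@@H](C)[C@@H]3CCC(=C)[C@@H]2C[C@@H]1OC(C)=O | intermediate
6 | 10'α,14'-diol of 5 (not isolated) | CC1=C2[C@H]3OC(=O)[C@@H](C)[C@@H]3CC[C@@](CO)(O)[C@@H]2C[C@@H]1OC(C)=O | intermediate
7 | 3'β-acetoxy-10'-oxo-14'-norguai-4'-en-12',6'α-olide | CC1=C2[C@H]3OC(=O)[C@@H](C)[C@@H]3CCC(=O)[C@@H]2C[C@@H]1OC(C)=O | intermediate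
8 | 3'β-acetoxy-10'β-hydroxyguai-4'-en-12',6'α-olide | CC1=C2[C@H]3OC(=O)[C@@H](C)[C@@H]3CC[C@](C)(O)[C@@H]2C[C@@H]1OC(C)=O | intermediate
9 | 10'β-hydroxy-1'αH-guaia-2',4'-dien-12',6'α-olide | CC1=C2[C@H]3OC(=O)[C@@H](C)[C@@H]3CC[C@](C)(O)[C@@H]2C=C1 | intermediate
10 | cyclopent-4-ene-1,3-dione | O=C1C=CC(=O)C1 | starting material
11 | endo Diels–Alder adduct, ring A 1,3-dione | O=C1CC(=O)[C@H]2[C@@H]3[C@@H]4[C@@]([C@H]5OC(=O)[C@@H](C)[C@@H]5CC[C@]4(C)O)(C(C)=C3)[C@@H]12 | intermediate
12 | vinylogous acyl triflate (C1–OTf) | O=C1C=C(OS(=O)(=O)C(F)(F)F)[C@H]2[C@@H]3[C@@H]4[C@@]([C@H]5OC(=O)[C@@H](C)[C@@H]5CC[C@]4(C)O)(C(C)=C3)[C@@H]12 | intermediate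
13 | ring A enone (C4=O, C5=C1) | O=C1C=C[C@H]2[C@@H]3[C@@H]4[C@@]([C@H]5OC(=O)[C@@H](C)[C@@H]5CC[C@]4(C)O)(C(C)=C3)[C@@H]12 | intermediate
14 | 5-iodo enone | O=C1C(I)=C[C@H]2[C@@H]3[C@@H]4[C@@]([C@H]5OC(=O)[C@@H](C)[C@@H]5CC[C@]4(C)O)(C(C)=C3)[C@@H]12 | intermediate
15 | iodo diene (C4=C15H2, C5(I)=C1H) | C=C1C(I)=C[C@H]2[C@@H]3[C@@H]4[C@@]([C@H]5OC(=O)[C@@H](C)[C@@H]5CC[C@]4(C)O)(C(C)=C3)[C@@H]12 | intermediate
16 | cage alcohol (C10'–O–C4' ether, 3'-exo-OH) | C=C1C(I)=C[C@H]2[C@@H]3[C@@H]4[C@]5([C@H]6OC(=O)[C@@H](C)[C@@H]6CC[C@]4(C)O[C@@]5(C)[C@H]3O)[C@@H]12 | intermediate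
17 | 3'-O-TBS ether of 16 | C=C1C(I)=C[C@H]2[C@@H]3[C@@H]4[C@]5([C@H]6OC(=O)[C@@H](C)[C@@H]6CC[C@]4(C)O[C@@]5(C)[C@H]3O[Si](C)(C)C(C)(C)C)[C@@H]12 | intermediate
18 | tributyl(1-ethoxyvinyl)stannane | CCCC[Sn](CCCC)(CCCC)C(=C)OCC | starting material
19 | triene enol ether | C=C1C(C(=C)OCC)=C[C@H]2[C@@H]3[C@@H]4[C@]5([C@H]6OC(=O)[C@@H](C)[C@@H]6CC[C@]4(C)O[C@@]5(C)[C@H]3O[Si](C)(C)C(C)(C)C)[C@@H]12 | intermediate
20 | 2-bromo-N-methoxy-N-methylacetamide | CON(C)C(=O)CBr | starting material
21 | 2-diazo-N-methoxy-N-methylacetamide | CON(C)C(=O)C=[N+]=[N-] | intermediate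
22 | ethoxycyclopropane N-methoxy-N-methylamide | C=C1C([C@@]7(OCC)C[C@H]7C(=O)N(C)OC)=C[C@H]2[C@@H]3[C@@H]4[C@]5([C@H]6OC(=O)[C@@H](C)[C@@H]6CC[C@]4(C)O[C@@]5(C)[C@H]3O[Si](C)(C)C(C)(C)C)[C@@H]12 | intermediate
23 | ethoxycyclopropane carbaldehyde | C=C1C([C@@]7(OCC)C[C@H]7C=O)=C[C@H]2[C@@H]3[C@@H]4[C@]5([C@H]6OC(=O)[C@@H](C)[C@@H]6CC[C@]4(C)O[C@@]5(C)[C@H]3O[Si](C)(C)C(C)(C)C)[C@@H]12 | intermediate
24 | 1,1-bis(pinacolboryl)ethane | CC(B1OC(C)(C)C(C)(C)O1)B1OC(C)(C)C(C)(C)O1 | starting material
25 | 1-lithio-1,1-bis(pinacolboryl)ethane (not isolated) | [Li]C(C)(B1OC(C)(C)C(C)(C)O1)B1OC(C)(C)C(C)(C)O1 | intermediate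
26 | rearrangement substrate, cis-ethoxycyclopropane with (Z)-alkenylboronate | C=C1C([C@@]7(OCC)C[C@H]7/C=C(\C)B8OC(C)(C)C(C)(C)O8)=C[C@H]2[C@@H]3[C@@H]4[C@]5([C@H]6OC(=O)[C@@H](C)[C@@H]6CC[C@]4(C)O[C@@]5(C)[C@H]3O[Si](C)(C)C(C)(C)C)[C@@H]12 | intermediate
27 | rearrangement product, hydroazulene tertiary allylboronate | C=C1C2=C(OCC)CC=C[C@](C)(B7OC(C)(C)C(C)(C)O7)[C@@H]2[C@H]2[C@@H]3[C@@H]4[C@]5([C@H]6OC(=O)[C@@H](C)[C@@H]6CC[C@]4(C)O[C@@]5(C)[C@H]3O[Si](C)(C)C(C)(C)C)[C@@H]12 | intermediate
28 | 10β-hydroxy hydroazulene dienol ether | C=C1C2=C(OCC)CC=C[C@](C)(O)[C@@H]2[C@H]2[C@@H]3[C@@H]4[C@]5([C@H]6OC(=O)[C@@H](C)[C@@H]6CC[C@]4(C)O[C@@]5(C)[C@H]3O[Si](C)(C)C(C)(C)C)[C@@H]12 | intermediate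
29 | dienone alcohol | CC1=C2C(=O)CC=C[C@](C)(O)[C@@H]2[C@H]2[C@@H]3[C@@H]4[C@]5([C@H]6OC(=O)[C@@H](C)[C@@H]6CC[C@]4(C)O[C@@]5(C)[C@H]3O[Si](C)(C)C(C)(C)C)[C@@H]12 | intermediate
30 | enone alcohol | CC1=C2C(=O)CCC[C@](C)(O)[C@@H]2[C@H]2[C@@H]3[C@@H]4[C@]5([C@H]6OC(=O)[C@@H](C)[C@@H]6CC[C@]4(C)O[C@@]5(C)[C@H]3O[Si](C)(C)C(C)(C)C)[C@@H]12 | intermediate
31 | 10-O-TES enone | CC1=C2C(=O)CCC[C@](C)(O[Si](CC)(CC)CC)[C@@H]2[C@H]2[C@@H]3[C@@H]4[C@]5([C@H]6OC(=O)[C@@H](C)[C@@H]6CC[C@]4(C)O[C@@]5(C)[C@H]3O[Si](C)(C)C(C)(C)C)[C@@H]12 | intermediate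
32 | ethyl (S)-2-(trifluoromethylsulfonyloxy)propanoate | C[C@H](OS(=O)(=O)C(F)(F)F)C(=O)OCC | starting material
33 | lithium C6=C7 enolate of 31 (not isolated) | [Li+].CC1=C2C([O-])=CCC[C@](C)(O[Si](CC)(CC)CC)[C@@H]2[C@H]2[C@@H]3[C@@H]4[C@]5([C@H]6OC(=O)[C@@H](C)[C@@H]6CC[C@]4(C)O[C@@]5(C)[C@H]3O[Si](C)(C)C(C)(C)C)[C@@H]12 | intermediate
34 | C7-alkylated keto ester (H-7 α, 11S) | CC1=C2C(=O)[C@H]([C@H](C)C(=O)OCC)CC[C@](C)(O[Si](CC)(CC)CC)[C@@H]2[C@H]2[C@@H]3[C@@H]4[C@]5([C@H]6OC(=O)[C@@H](C)[C@@H]6CC[C@]4(C)O[C@@]5(C)[C@H]3O[Si](C)(C)C(C)(C)C)[C@@H]12 | intermediate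
35 | 6α-hydroxy ester (not isolated) | CC1=C2[C@@H](O)[C@H]([C@H](C)C(=O)OCC)CC[C@](C)(O[Si](CC)(CC)CC)[C@@H]2[C@H]2[C@@H]3[C@@H]4[C@]5([C@H]6OC(=O)[C@@H](C)[C@@H]6CC[C@]4(C)O[C@@]5(C)[C@H]3O[Si](C)(C)C(C)(C)C)[C@@H]12 | intermediate
36 | 3'-O-TBS-10-O-TES-anabsin | CC1=C2[C@H]3OC(=O)[C@@H](C)[C@@H]3CC[C@](C)(O[Si](CC)(CC)CC)[C@@H]2[C@H]2[C@@H]3[C@@H]4[C@]5([C@H]6OC(=O)[C@@H](C)[C@@H]6CC[C@]4(C)O[C@@]5(C)[C@H]3O[Si](C)(C)C(C)(C)C)[C@@H]12 | intermediate
37 | anabsin | CC1=C2[C@H]3OC(=O)[C@@H](C)[C@@H]3CC[C@](C)(O)[C@@H]2[C@H]2[C@@H]3[C@@H]4[C@]5([C@H]6OC(=O)[C@@H](C)[C@@H]6CC[C@]4(C)O[C@@]5(C)[C@H]3O)[C@@H]12 | target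

Total step count: 27. Longest linear sequence: 26 (steps 1–15 and 17–27).

Steps most likely to fail

Step 20. The trans and face-mismatched cyclopropanes may not funnel cleanly. The temperature they need also permits 1,3-migration of boron in the tertiary allylboronate and slow loss of alkene geometry. The fallback sets out from 26 and brings the oxygen onto C10 before the rearrangement. Anhydrous Me3NO in toluene should oxidise the alkenylboronate with retention of geometry to the (E)-enol pinacol borate F1. This is an oxygen-donor alkene of the type for which this rearrangement is well established. Heating should give the tertiary pinacol borate F2, in which boron sits on oxygen and can no longer travel along the allyl system. Aqueous work-up rejoins the route at 28.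

Step 13. The perrhenate ester may fail to engage the shielded alkene. Alternatively, acid liberated in the flask may simply add the hydroxyl across C3'=C4' without oxygenating C3'. The fallback sets out from 15 and separates oxygenation from ring closure. VO(acac)2/t-BuOOH epoxidation directed by the 10'-hydroxyl should give the 3',4'-exo-epoxide F3. Et2Al(TMP) should isomerise it to the exo allylic alcohol with a C4'=C15' methylene group F4. Intramolecular oxymercuration with Hg(OCOCF3)2 acts at the only alkene that has a hydroxyl within reach, closing O–C4' to give the organomercurial cage alcohol F5. NaBH4/NaOH then replaces mercury by hydrogen and rejoins the route at 16.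

Step 25. The basic cross-conjugated enolate may eliminate the secondary triflate instead of displacing it, and facial selectivity at C7 may be poor. The fallback sets out from 29, one stage earlier, while C8=C9 is still present. TESOTf/2,6-lutidine gives the silyl ether of the dienone F6. KHMDS forms the extended C6–C9 dienolate, which is less basic and flatter. α-Alkylation at C7 with 32 should then give the Δ8 keto ester F7. Diimide reduction of C8=C9 rejoins the route at 34.

Further compounds
F1 | step 20 | (E)-enol pinacol borate of the rearrangement substrate | C=C1C([C@@]7(OCC)C[C@H]7/C=C(\C)OB8OC(C)(C)C(C)(C)O8)=C[C@H]2[C@@H]3[C@@H]4[C@]5([C@H]6OC(=O)[C@@H](C)[C@@H]6CC[C@]4(C)O[C@@]5(C)[C@H]3O[Si](C)(C)C(C)(C)C)[C@@H]12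
F2 | step 20 | tertiary pinacol borate of 28 | C=C1C2=C(OCC)CC=C[C@](C)(OB7OC(C)(C)C(C)(C)O7)[C@@H]2[C@H]2[C@@H]3[C@@H]4[C@]5([C@H]6OC(=O)[C@@H](C)[C@@H]6CC[C@]4(C)O[C@@]5(C)[C@H]3O[Si](C)(C)C(C)(C)C)[C@@H]12
F3 | step 13 | 3',4'-exo-epoxide of 15 | C=C1C(I)=C[C@H]2[C@@H]3[C@@H]4[C@@]([C@H]5OC(=O)[C@@H](C)[C@@H]5CC[C@]4(C)O)([C@@]7(C)O[C@H]73)[C@@H]12
F4 | step 13 | 3'-exo-hydroxy-4'(15')-methylene diol | C=C1C(I)=C[C@H]2[C@@H]3[C@@H]4[C@@]([C@H]5OC(=O)[C@@H](C)[C@@H]5CC[C@]4(C)O)(C(=C)[C@H]3O)[C@@H]12
F5 | step 13 | 15'-(trifluoroacetoxymercurio) cage alcohol | C=C1C(I)=C[C@H]2[C@@H]3[C@@H]4[C@]5([C@H]6OC(=O)[C@@H](C)[C@@H]6CC[C@]4(C)O[C@@]5(C[Hg]OC(=O)C(F)(F)F)[C@H]3O)[C@@H]12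
F6 | step 25 | 10-O-TES ether of 29 | CC1=C2C(=O)CC=C[C@](C)(O[Si](CC)(CC)CC)[C@@H]2[C@H]2[C@@H]3[C@@H]4[C@]5([C@H]6OC(=O)[C@@H](C)[C@@H]6CC[C@]4(C)O[C@@]5(C)[C@H]3O[Si](C)(C)C(C)(C)C)[C@@H]12
F7 | step 25 | C7-alkylated Δ8 keto ester | CC1=C2C(=O)[C@H]([C@H](C)C(=O)OCC)C=C[C@](C)(O[Si](CC)(CC)CC)[C@@H]2[C@H]2[C@@H]3[C@@H]4[C@]5([C@H]6OC(=O)[C@@H](C)[C@@H]6CC[C@]4(C)O[C@@]5(C)[C@H]3O[Si](C)(C)C(C)(C)C)[C@@H]12
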